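**Retrosynthetic overview**
1. The C3 isobutyrate, the oxirane (tosylate closure of a masked 1,2‑diol) and the C5 enoate (acylation of an allylic alcohol made by allylic hydroxylation of the exocyclic methylene) are installed last.
2. The cyclopentane is closed second, at C1–C2, by a nickel‑catalysed borylative alkyne–aldehyde cyclisation on a trans‑2,3‑disubstituted methylidenecyclohexane; an Evans–Tishchenko reduction then sets the side‑chain carbinol and places the O‑2 isobutyrate.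
3. The ynal comes from a 4‑substituted cyclohexenone by conjugate propynylation and a catalyst‑controlled glyoxylate Mukaiyama aldol.
4. The cyclohexane is formed first, by an organocatalytic Michael/aldol annulation of methyl vinyl ketone with an aldehyde made from (S)‑2‑methylglycidol (source of the oxirane stereocentre).
5. The acid side chain is made separately from ethyl (S)‑lactate (Horner–Wadsworth–Emmons) and joined as its acid chloride.

Assumption: compounds 1, 10, 14, 17, 20 and 26 are bought as such (1 and 10 as single enantiomers).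
Convention: bicyclic compounds use octahydro‑1H‑indene locants (C1 two‑carbon side chain, C2 and C3 isobutyrate oxygens, C4 methylidene, C5 enoate oxygen, C7 three‑carbon unit); β is the side of H‑7a, α the side of H‑3a. The SMILES fix the absolute configuration.

**Fragment A: acid chloride (steps 1–8)**

Step 1
Reactants: 1 ethyl (S)-lactate
Product: 2 ethyl (S)-2-[(tert-butyldimethylsilyl)oxy]propanoate
Conditions: TBSCl, imidazole, DMF, 0 → 23 °C
Reagents that add atoms: tert-butyldimethylsilyl chloride, CC(C)(C)[Si](C)(C)Cl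
Why: Standard O‑silylation masks the hydroxyl for the organometallic steps; the stereocentre is not touched.

Step 2
Reactants: 2 ethyl (S)-2-[(tert-butyldimethylsilyl)oxy]propanoate
Product: 3 (S)-2-[(tert-butyldimethylsilyl)oxy]-N-methoxy-N-methylpropanamide
Conditions: MeNH(OMe)·HCl, i-PrMgCl, THF, −20 → 0 °C
Reagents that add atoms: N,O-dimethylhydroxylamine hydrochloride, CNOC.Cl
Why: Weinreb amide formation by the magnesium amide made in the flask is fast at low temperature and does not enolise the α‑silyloxy ester.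

Step 3
Reactants: 3 (S)-2-[(tert-butyldimethylsilyl)oxy]-N-methoxy-N-methylpropanamide
Product: 4 (S)-3-[(tert-butyldimethylsilyl)oxy]butan-2-one
Conditions: MeMgBr, THF, −78 → 0 °C
Reagents that add atoms: methylmagnesium bromide, C[Mg]Br
Why: Grignard addition to a Weinreb amide stops at the ketone because the chelated tetrahedral intermediate survives until work‑up.

Step 4
Reactants: 4 (S)-3-[(tert-butyldimethylsilyl)oxy]butan-2-one
Product: 5 tert-butyl (S,E)-4-[(tert-butyldimethylsilyl)oxy]-3-methylpent-2-enoate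
Conditions: (EtO)2P(O)CH2CO2t-Bu, NaH, THF, 0 → 23 °C
Reagents that add atoms: tert-butyl 2-(diethoxyphosphoryl)acetate, CCOP(=O)(OCC)CC(=O)OC(C)(C)C
Why: Horner–Wadsworth–Emmons olefination of the α‑silyloxy methyl ketone places the ester trans to the larger CH(OTBS)CH3 group, giving the (E)‑enoate without racemisation.

Step 5
Reactants: 5 tert-butyl (S,E)-4-[(tert-butyldimethylsilyl)oxy]-3-methylpent-2-enoate
Product: 6 tert-butyl (S,E)-4-hydroxy-3-methylpent-2-enoate
Conditions: Bu4NF, THF, 0 °C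
Reagents that add atoms: none
Why: Fluoride desilylation; the (E)‑hydroxy ester cannot lactonise, so the alkene geometry is kept.

Step 6
Reactants: 6 tert-butyl (S,E)-4-hydroxy-3-methylpent-2-enoate
Product: 7 tert-butyl (S,E)-4-acetoxy-3-methylpent-2-enoate
Conditions: Ac2O, pyridine, DMAP (cat.), CH2Cl2, 0 → 23 °C
Reagents that add atoms: acetic anhydride, CC(=O)OC(C)=O
Why: DMAP‑catalysed acetylation of the secondary allylic alcohol with retention.

Step 7
Reactants: 7 tert-butyl (S,E)-4-acetoxy-3-methylpent-2-enoate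
Product: 8 (S,E)-4-acetoxy-3-methylpent-2-enoic acid
Conditions: CF3CO2H, CH2Cl2, 0 → 23 °C
Reagents that add atoms: none
Why: Acidolysis of the tert‑butyl ester (loss of isobutene) leaves the acetate and the electron‑poor allylic centre intact.

Step 8
Reactants: 8 (S,E)-4-acetoxy-3-methylpent-2-enoic acid
Product: 9 (S,E)-4-acetoxy-3-methylpent-2-enoyl chloride
Conditions: (COCl)2, DMF (cat.), CH2Cl2, 0 → 23 °C, then evaporation
Reagents that add atoms: oxalyl chloride, O=C(Cl)C(=O)Cl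
Why: Vilsmeier‑type acid chloride formation under neutral conditions gives an acylating agent strong enough for a hindered axial alcohol.

**Fragment B and assembly (steps 9–23)**

Step 9
Reactants: 10 (S)-2-methylglycidol
Product: 11 (R)-2-methylpent-4-ene-1,2-diol
Conditions: CH2=CHMgBr (2.5 equiv), CuI (10 mol %), THF, −30 → 0 °C
Reagents that add atoms: vinylmagnesium bromide, C=C[Mg]Br
Why: Copper‑catalysed Grignard opening of the 2,2‑disubstituted epoxide at its CH2 (SN2) leaves the quaternary stereocentre untouched; the descriptor changes to R only through priorities.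

Step 10
Reactants: 11 (R)-2-methylpent-4-ene-1,2-diol
Product: 12 (R)-2,2,4-trimethyl-4-(prop-2-en-1-yl)-1,3-dioxolane
Conditions: Me2C(OMe)2, PPTS (cat.), CH2Cl2, 23 °C
Reagents that add atoms: 2,2-dimethoxypropane, COC(C)(C)OC
Why: Transacetalisation ties the tertiary/primary diol back as a compact acetonide that keeps the neighbouring carbon accessible.

Step 11
Reactants: 12 (R)-2,2,4-trimethyl-4-(prop-2-en-1-yl)-1,3-dioxolane
Product: 13 2-[(R)-2,2,4-trimethyl-1,3-dioxolan-4-yl]acetaldehyde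
Conditions: O3, CH2Cl2, −78 °C; then PPh3, −78 → 23 °C
Reagents that add atoms: ozone, [O-][O+]=O
Why: Ozonolysis with reductive work‑up cleaves the terminal alkene to the aldehyde, which is used crude.

Step 12
Reactants: 13 2-[(R)-2,2,4-trimethyl-1,3-dioxolan-4-yl]acetaldehyde; 14 methyl vinyl ketone
Product: 16 (S)-4-[(R)-2,2,4-trimethyl-1,3-dioxolan-4-yl]cyclohex-2-en-1-one, via keto aldehyde 15 (not isolated)
Conditions: (R)-α,α-diphenylprolinol trimethylsilyl ether (10 mol %), ethyl 3,4-dihydroxybenzoate (20 mol %), neat, 4 °C; then LiOH (cat.), i-PrOH, 23 °C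
Reagents that add atoms: none
Why: Enamine‑catalysed Michael addition followed by intramolecular aldol condensation (Robinson‑type annulation); the (R)‑catalyst shields one face of the (E)‑enamine and so sets the ring stereocentre (C4 of 16) under catalyst control.

Step 13
Reactants: 16 (S)-4-[(R)-2,2,4-trimethyl-1,3-dioxolan-4-yl]cyclohex-2-en-1-one; 17 prop-1-yn-1-ylmagnesium bromide
Product: 19 tert-butyldimethylsilyl enol ether of the 3,4-trans 3-propynyl ketone, via prop-1-yn-1-ylzinc bromide 18 (not isolated)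
Conditions: ZnBr2, THF, 0 °C; then 16, TBSOTf, Et2O–THF, −40 °C; Et3N
Reagents that add atoms: zinc bromide (in 18), [Zn+2].[Br-].[Br-]; tert-butyldimethylsilyl trifluoromethanesulfonate, CC(C)(C)[Si](C)(C)OS(=O)(=O)C(F)(F)F
Why: Silyl‑triflate‑promoted conjugate addition of the alkynylzinc occurs axially and anti to the bulky C4 substituent (3,4‑trans), and the enolate is trapped as the regiodefined silyl enol ether.

Step 14
Reactants: 19 tert-butyldimethylsilyl enol ether; 20 ethyl glyoxylate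
Product: 21 ethyl (R)-2-[(tert-butyldimethylsilyl)oxy]-2-{all-trans-6-oxo-2-(prop-1-yn-1-yl)-3-[(R)-2,2,4-trimethyl-1,3-dioxolan-4-yl]cyclohexyl}acetate
Conditions: [Cu((R,R)-t-Bu-box)](OTf)2 (10 mol %), CH2Cl2, −78 → −40 °C
Reagents that add atoms: none
Why: Mukaiyama aldol catalysed by a bis(oxazoline) complex of divalent copper: the chelated glyoxylate is attacked on its re face (catalyst control, (R)‑carbinol), the enol ether reacts anti to the C3 propynyl group with the epimerisable α‑centre resting equatorial (2,3‑trans), and silyl transfer gives the TBS ether directly.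

Step 15
Reactants: 21 keto ester
Product: 22 ethyl (R)-2-[(tert-butyldimethylsilyl)oxy]-2-{all-trans-6-methylidene-2-(prop-1-yn-1-yl)-3-[(R)-2,2,4-trimethyl-1,3-dioxolan-4-yl]cyclohexyl}acetate
Conditions: Zn, CH2Br2, TiCl4, THF/CH2Cl2, 0 → 23 °C
Reagents that add atoms: dibromomethane, BrCBr
Why: Takai–Lombardo methylenation is non‑basic, so the hindered β‑silyloxy ketone is methylenated without epimerisation or elimination, and the ester is untouched.

Step 16
Reactants: 22 methylidene ester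
Product: 23 (R)-2-[(tert-butyldimethylsilyl)oxy]-2-{all-trans-6-methylidene-2-(prop-1-yn-1-yl)-3-[(R)-2,2,4-trimethyl-1,3-dioxolan-4-yl]cyclohexyl}acetaldehyde
Conditions: i-Bu2AlH (1.1 equiv), toluene, −78 °C
Reagents that add atoms: none
Why: Partial reduction of the α‑silyloxy ester stops at the aldehyde because the chelated aluminium hemiacetal is stable at −78 °C.

Step 17
Reactants: 23 ynal
Product: 25 1β-acetyl-2α-hydroxy hydrindane, via alkenyl boronate 24 (not isolated)
Conditions: Ni(cod)2 (10 mol %), PCy3 (20 mol %), B2pin2 (1.5 equiv), THF, 23 → 45 °C; then NaBO3·4H2O, THF/H2O, 0 → 23 °C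
Reagents that add atoms: bis(pinacolato)diboron (boron of 24), CC1(C)OB(B2OC(C)(C)C(C)(C)O2)OC1(C)C; sodium perborate (ketone oxygen of 25), [Na+].[O-]OB=O
Why: Proposed new method: a borylative alkyne–aldehyde cyclisation in which zerovalent nickel couples the tethered alkyne and aldehyde by oxidative cyclisation to an oxanickelacyclopentene (forming the C1–C2 bond and the cyclopentane, with the C2 oxygen trans to the C3 silyloxy group), B2pin2 cleaves the Ni–O bond by σ‑bond metathesis and C–B reductive elimination gives the exocyclic alkenyl boronate 24, whose perborate oxidation unveils the methyl ketone while the epimerisable C1 centre settles trans to both neighbours; the closest known reactions are the nickel‑catalysed reductive cyclisation of ynals with silanes and the nickel‑catalysed borylative coupling of dienes with aldehydes.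

Step 18
Reactants: 25 β-hydroxy ketone; 26 isobutyraldehyde
Product: 28 1β-[(S)-1-acetoxyethyl] 2α-isobutyrate, via hydroxy isobutyrate 27 (not isolated)
Conditions: SmI2 (30 mol %), THF, −10 °C; then Ac2O, pyridine, DMAP, 0 → 23 °C
Reagents that add atoms: acetic anhydride, CC(=O)OC(C)=O
Why: Evans–Tishchenko reduction: the C2 hydroxyl forms a hemiacetal with isobutyraldehyde and samarium‑bound intramolecular hydride transfer gives the 1,3‑anti (S)‑carbinol while leaving the isobutyrate on O‑2; the free carbinol is acetylated in the same flask before any acyl migration.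

Step 19
Reactants: 28 silyl ether diester
Product: 29 5α-allylic alcohol
Conditions: SeO2 (0.5 equiv), t-BuOOH, CH2Cl2, 23 °C
Reagents that add atoms: selenium dioxide, O=[Se]=O; tert-butyl hydroperoxide, CC(C)(C)OO
Why: Allylic hydroxylation (ene reaction then [2,3]‑sigmatropic shift) at the only allylic CH2 (C5) is expected to deliver oxygen axially (5α) on the locked trans‑hydrindane chair, while the tertiary C3a–H is hindered and deactivated.

Step 20
Reactants: 29 5α-allylic alcohol; 9 (S,E)-4-acetoxy-3-methylpent-2-enoyl chloride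
Product: 30 5α-enoate
Conditions: pyridine, DMAP (cat.), CH2Cl2, 0 → 23 °C
Reagents that add atoms: none
Why: DMAP‑catalysed acylation of the only free hydroxyl with retention at C5; low temperature limits deconjugation of the enoate.

Step 21
Reactants: 30 5α-enoate
Product: 31 triol
Conditions: aq. HF (48 %), MeCN, 0 → 23 °C
Reagents that add atoms: none
Why: Acidic global deprotection removes the C3 silyl ether and hydrolyses the acetonide in one operation without touching the esters or any stereocentre.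

Step 22
Reactants: 31 triol
Product: 33 3β-hydroxy oxirane, via primary tosylate 32 (not isolated)
Conditions: TsCl, Et3N, Bu2SnO (5 mol %), CH2Cl2, 0 → 23 °C; then DBU, 0 → 23 °C
Reagents that add atoms: p-toluenesulfonyl chloride (in 32), Cc1ccc(cc1)S(=O)(=O)Cl
Why: Tin‑catalysed sulfonylation selects the primary hydroxyl of the 1,2‑diol over the hindered C3 alcohol, and intramolecular Williamson closure (3‑exo‑tet) by the tertiary alkoxide forms the oxirane without breaking a bond at the quaternary stereocentre.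

Step 23
Reactants: 33 3β-hydroxy oxirane
Product: 34 CNP0131236.1
Conditions: i-PrCOCl, Et3N, DMAP (cat.), CH2Cl2, 0 °C
Reagents that add atoms: 2-methylpropanoyl chloride, CC(C)C(=O)Cl
Why: DMAP‑catalysed acylation of the last free hydroxyl (C3) under buffered conditions that the oxirane tolerates.

**Compound list**

1 | ethyl (S)-2-hydroxypropanoate (ethyl (S)-lactate) | C[C@H](O)C(=O)OCC | starting material
2 | ethyl (S)-2-[(tert-butyldimethylsilyl)oxy]propanoate | C[C@H](O[Si](C)(C)C(C)(C)C)C(=O)OCC | intermediate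
3 | (S)-2-[(tert-butyldimethylsilyl)oxy]-N-methoxy-N-methylpropanamide | C[C@H](O[Si](C)(C)C(C)(C)C)C(=O)N(C)OC | intermediate
4 | (S)-3-[(tert-butyldimethylsilyl)oxy]butan-2-one | C[C@H](O[Si](C)(C)C(C)(C)C)C(C)=O | intermediate
5 | tert-butyl (S,E)-4-[(tert-butyldimethylsilyl)oxy]-3-methylpent-2-enoate | CC(C)(C)OC(=O)/C=C(\C)[C@H](C)O[Si](C)(C)C(C)(C)C | intermediate
6 | tert-butyl (S,E)-4-hydroxy-3-methylpent-2-enoate | CC(C)(C)OC(=O)/C=C(\C)[C@H](C)O | intermediate
7 | tert-butyl (S,E)-4-acetoxy-3-methylpent-2-enoate | CC(C)(C)OC(=O)/C=C(\C)[C@H](C)OC(C)=O | intermediate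
8 | (S,E)-4-acetoxy-3-methylpent-2-enoic acid | OC(=O)/C=C(\C)[C@H](C)OC(C)=O | intermediate
9 | (S,E)-4-acetoxy-3-methylpent-2-enoyl chloride | ClC(=O)/C=C(\C)[C@H](C)OC(C)=O | intermediate
10 | (S)-(2-methyloxiran-2-yl)methanol ((S)-2-methylglycidol) | C[C@]1(CO)CO1 | starting material
11 | (R)-2-methylpent-4-ene-1,2-diol | C=CC[C@@](C)(O)CO | intermediate
12 | (R)-2,2,4-trimethyl-4-(prop-2-en-1-yl)-1,3-dioxolane | C=CC[C@]1(C)COC(C)(C)O1 | intermediate
13 | 2-[(R)-2,2,4-trimethyl-1,3-dioxolan-4-yl]acetaldehyde | O=CC[C@]1(C)COC(C)(C)O1 | intermediate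
14 | but-3-en-2-one (methyl vinyl ketone) | CC(=O)C=C | starting material
15 | (R)-5-oxo-2-[(R)-2,2,4-trimethyl-1,3-dioxolan-4-yl]hexanal | O=C[C@@H]([C@]1(C)COC(C)(C)O1)CCC(C)=O | intermediate (not isolated)
16 | (S)-4-[(R)-2,2,4-trimethyl-1,3-dioxolan-4-yl]cyclohex-2-en-1-one | O=C1C=C[C@@H]([C@]2(C)COC(C)(C)O2)CC1 | intermediate
17 | prop-1-yn-1-ylmagnesium bromide | CC#C[Mg]Br | starting material
18 | prop-1-yn-1-ylzinc bromide | CC#C[Zn]Br | intermediate (not isolated)
19 | tert-butyldimethyl{[(3S,4S)-3-(prop-1-yn-1-yl)-4-[(R)-2,2,4-trimethyl-1,3-dioxolan-4-yl]cyclohex-1-en-1-yl]oxy}silane (3,4-trans) | CC(C)(C)[Si](C)(C)OC1=C[C@H](C#CC)[C@@H]([C@]2(C)COC(C)(C)O2)CC1 | intermediate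
20 | ethyl 2-oxoacetate (ethyl glyoxylate) | O=CC(=O)OCC | starting material
21 | ethyl (R)-2-[(tert-butyldimethylsilyl)oxy]-2-{all-trans-6-oxo-2-(prop-1-yn-1-yl)-3-[(R)-2,2,4-trimethyl-1,3-dioxolan-4-yl]cyclohexyl}acetate | O=C1[C@@H]([C@@H](O[Si](C)(C)C(C)(C)C)C(=O)OCC)[C@H](C#CC)[C@@H]([C@]2(C)COC(C)(C)O2)CC1 | intermediate
22 | ethyl (R)-2-[(tert-butyldimethylsilyl)oxy]-2-{all-trans-6-methylidene-2-(prop-1-yn-1-yl)-3-[(R)-2,2,4-trimethyl-1,3-dioxolan-4-yl]cyclohexyl}acetate | C=C1[C@@H]([C@@H](O[Si](C)(C)C(C)(C)C)C(=O)OCC)[C@H](C#CC)[C@@H]([C@]2(C)COC(C)(C)O2)CC1 | intermediate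
23 | (R)-2-[(tert-butyldimethylsilyl)oxy]-2-{all-trans-6-methylidene-2-(prop-1-yn-1-yl)-3-[(R)-2,2,4-trimethyl-1,3-dioxolan-4-yl]cyclohexyl}acetaldehyde | C=C1[C@@H]([C@@H](O[Si](C)(C)C(C)(C)C)C=O)[C@H](C#CC)[C@@H]([C@]2(C)COC(C)(C)O2)CC1 | intermediate
24 | 3β-[(tert-butyldimethylsilyl)oxy]-4-methylidene-2α-[(pinacolatoboryl)oxy]-1-[1-(pinacolatoboryl)ethylidene]-7β-[(R)-2,2,4-trimethyl-1,3-dioxolan-4-yl]-(3aα-H,7aβ-H)-octahydro-1H-indene (C-boryl group cis to C2) | C=C1[C@H]2[C@@H](O[Si](C)(C)C(C)(C)C)[C@H](OB3OC(C)(C)C(C)(C)O3)/C(=C(/C)B3OC(C)(C)C(C)(C)O3)[C@@H]2[C@@H]([C@]2(C)COC(C)(C)O2)CC1 | intermediate (not isolated)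
25 | 1-{3β-[(tert-butyldimethylsilyl)oxy]-2α-hydroxy-4-methylidene-7β-[(R)-2,2,4-trimethyl-1,3-dioxolan-4-yl]-(3aα-H,7aβ-H)-octahydro-1H-inden-1β-yl}ethan-1-one | C=C1[C@H]2[C@@H](O[Si](C)(C)C(C)(C)C)[C@H](O)[C@@H](C(C)=O)[C@@H]2[C@@H]([C@]2(C)COC(C)(C)O2)CC1 | intermediate
26 | 2-methylpropanal (isobutyraldehyde) | CC(C)C=O | starting material
27 | 3β-[(tert-butyldimethylsilyl)oxy]-1β-[(S)-1-hydroxyethyl]-4-methylidene-7β-[(R)-2,2,4-trimethyl-1,3-dioxolan-4-yl]-(3aα-H,7aβ-H)-octahydro-1H-inden-2α-yl 2-methylpropanoate | C=C1[C@H]2[C@@H](O[Si](C)(C)C(C)(C)C)[C@H](OC(=O)C(C)C)[C@@H]([C@H](C)O)[C@@H]2[C@@H]([C@]2(C)COC(C)(C)O2)CC1 | intermediate (not isolated)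
28 | 1β-[(S)-1-acetoxyethyl]-3β-[(tert-butyldimethylsilyl)oxy]-4-methylidene-7β-[(R)-2,2,4-trimethyl-1,3-dioxolan-4-yl]-(3aα-H,7aβ-H)-octahydro-1H-inden-2α-yl 2-methylpropanoate | C=C1[C@H]2[C@@H](O[Si](C)(C)C(C)(C)C)[C@H](OC(=O)C(C)C)[C@@H]([C@H](C)OC(C)=O)[C@@H]2[C@@H]([C@]2(C)COC(C)(C)O2)CC1 | intermediate
29 | 1β-[(S)-1-acetoxyethyl]-3β-[(tert-butyldimethylsilyl)oxy]-5α-hydroxy-4-methylidene-7β-[(R)-2,2,4-trimethyl-1,3-dioxolan-4-yl]-(3aα-H,7aβ-H)-octahydro-1H-inden-2α-yl 2-methylpropanoate | C=C1[C@H]2[C@@H](O[Si](C)(C)C(C)(C)C)[C@H](OC(=O)C(C)C)[C@@H]([C@H](C)OC(C)=O)[C@@H]2[C@@H]([C@]2(C)COC(C)(C)O2)C[C@@H]1O | intermediate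
30 | 1β-[(S)-1-acetoxyethyl]-3β-[(tert-butyldimethylsilyl)oxy]-4-methylidene-2α-(2-methylpropanoyloxy)-7β-[(R)-2,2,4-trimethyl-1,3-dioxolan-4-yl]-(3aα-H,7aβ-H)-octahydro-1H-inden-5α-yl (S,E)-4-acetoxy-3-methylpent-2-enoate | C=C1[C@H]2[C@@H](O[Si](C)(C)C(C)(C)C)[C@H](OC(=O)C(C)C)[C@@H]([C@H](C)OC(C)=O)[C@@H]2[C@@H]([C@]2(C)COC(C)(C)O2)C[C@@H]1OC(=O)/C=C(\C)[C@H](C)OC(C)=O | intermediate
31 | 1β-[(S)-1-acetoxyethyl]-7β-[(R)-1,2-dihydroxypropan-2-yl]-3β-hydroxy-4-methylidene-2α-(2-methylpropanoyloxy)-(3aα-H,7aβ-H)-octahydro-1H-inden-5α-yl (S,E)-4-acetoxy-3-methylpent-2-enoate | C=C1[C@H]2[C@@H](O)[C@H](OC(=O)C(C)C)[C@@H]([C@H](C)OC(C)=O)[C@@H]2[C@@H]([C@@](C)(O)CO)C[C@@H]1OC(=O)/C=C(\C)[C@H](C)OC(C)=O | intermediate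
32 | primary p-toluenesulfonate of 31 (7β-[(R)-2-hydroxy-1-(tosyloxy)propan-2-yl]) | C=C1[C@H]2[C@@H](O)[C@H](OC(=O)C(C)C)[C@@H]([C@H](C)OC(C)=O)[C@@H]2[C@@H]([C@@](C)(O)COS(=O)(=O)c3ccc(C)cc3)C[C@@H]1OC(=O)/C=C(\C)[C@H](C)OC(C)=O | intermediate (not isolated)
33 | 1β-[(S)-1-acetoxyethyl]-3β-hydroxy-4-methylidene-2α-(2-methylpropanoyloxy)-7β-[(R)-2-methyloxiran-2-yl]-(3aα-H,7aβ-H)-octahydro-1H-inden-5α-yl (S,E)-4-acetoxy-3-methylpent-2-enoate | C=C1[C@H]2[C@@H](O)[C@H](OC(=O)C(C)C)[C@@H]([C@H](C)OC(C)=O)[C@@H]2[C@@H]([C@]2(C)CO2)C[C@@H]1OC(=O)/C=C(\C)[C@H](C)OC(C)=O | intermediate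
34 | CNP0131236.1: 1β-[(S)-1-acetoxyethyl]-4-methylidene-2α,3β-bis(2-methylpropanoyloxy)-7β-[(R)-2-methyloxiran-2-yl]-(3aα-H,7aβ-H)-octahydro-1H-inden-5α-yl (S,E)-4-acetoxy-3-methylpent-2-enoate | C=C1[C@H]2[C@@H](OC(=O)C(C)C)[C@H](OC(=O)C(C)C)[C@@H]([C@H](C)OC(C)=O)[C@@H]2[C@@H]([C@]2(C)CO2)C[C@@H]1OC(=O)/C=C(\C)[C@H](C)OC(C)=O | target

**Step count and risk**

Total step count: 23. Longest linear sequence: 15 steps (steps 9–23, from 10 to 34); the acid chloride branch (steps 1–8) joins at step 20.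

Steps most likely to fail:

Step 14 (catalyst‑controlled glyoxylate aldol; risks are poor selectivity at the carbinol carbon in a mismatched case and slow silyl transfer from a TBS enol ether). The fallback sets out from 19. A BF3·OEt2‑promoted Mukaiyama aldol with 20, without chiral catalyst, gives the hydroxy keto ester F1 as a mixture at the carbinol carbon. Zn/CH2Br2/TiCl4 methylenation gives the methylidene hydroxy ester F2. Dess–Martin oxidation gives the α‑keto ester F3, which erases the mixture. Reagent‑controlled reduction (B‑methyl CBS oxazaborolidine of the hand that gives the (R)‑alcohol, catecholborane, −78 °C) gives the (R)‑hydroxy ester F4. Silylation with TBSOTf/2,6‑lutidine comes back to the route at 22.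

Step 17 (the proposed nickel‑catalysed borylative cyclisation; risks are Tishchenko or hydroacylation side reactions of the aldehyde and slow Ni–O/B–B exchange). The fallback uses known chemistry and sets out from 23. AgSbF6‑catalysed intramolecular alkyne–carbonyl metathesis (DCE, 60 °C) gives the bicyclic 1‑acetylcyclopentene F5. Copper‑catalysed conjugate borylation (CuCl, NaOt‑Bu, Xantphos, B2pin2, MeOH, THF) adds boron at C2 anti to the C3 silyloxy group and gives the β‑boryl ketone F6. NaBO3 oxidation with retention, with C1 equilibrating trans, comes back to the route at 25.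

Step 19 (SeO2 hydroxylation; risks are over‑oxidation to the enone and the wrong C5 epimer). The fallback sets out from 28. SeO2 followed by Dess–Martin periodinane on the crude product converts everything to the α‑methylene ketone F7. NaBH4/CeCl3·7H2O reduction (1,2‑selective, axial hydride) gives the equatorial 5β‑alcohol F8. Mitsunobu esterification with acid 8 (PPh3, DIAD, toluene) inverts C5 and comes back to the route at 30.

Further compounds
F1 | step 14 | ethyl 2-hydroxy-2-{all-trans-6-oxo-2-(prop-1-yn-1-yl)-3-[(R)-2,2,4-trimethyl-1,3-dioxolan-4-yl]cyclohexyl}acetate (both carbinol epimers) | O=C1[C@@H](C(O)C(=O)OCC)[C@H](C#CC)[C@@H]([C@]2(C)COC(C)(C)O2)CC1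
F2 | step 14 | ethyl 2-hydroxy-2-{all-trans-6-methylidene-2-(prop-1-yn-1-yl)-3-[(R)-2,2,4-trimethyl-1,3-dioxolan-4-yl]cyclohexyl}acetate (both carbinol epimers) | C=C1[C@@H](C(O)C(=O)OCC)[C@H](C#CC)[C@@H]([C@]2(C)COC(C)(C)O2)CC1
F3 | step 14 | ethyl 2-oxo-2-{all-trans-6-methylidene-2-(prop-1-yn-1-yl)-3-[(R)-2,2,4-trimethyl-1,3-dioxolan-4-yl]cyclohexyl}acetate | C=C1[C@@H](C(=O)C(=O)OCC)[C@H](C#CC)[C@@H]([C@]2(C)COC(C)(C)O2)CC1
F4 | step 14 | ethyl (R)-2-hydroxy-2-{all-trans-6-methylidene-2-(prop-1-yn-1-yl)-3-[(R)-2,2,4-trimethyl-1,3-dioxolan-4-yl]cyclohexyl}acetate | C=C1[C@@H]([C@@H](O)C(=O)OCC)[C@H](C#CC)[C@@H]([C@]2(C)COC(C)(C)O2)CC1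
F5 | step 17 | 1-{3β-[(tert-butyldimethylsilyl)oxy]-4-methylidene-7β-[(R)-2,2,4-trimethyl-1,3-dioxolan-4-yl]-(3aα-H,7aβ-H)-3a,4,5,6,7,7a-hexahydro-3H-inden-1-yl}ethan-1-one | C=C1[C@H]2[C@@H](O[Si](C)(C)C(C)(C)C)C=C(C(C)=O)[C@@H]2[C@@H]([C@]2(C)COC(C)(C)O2)CC1
F6 | step 17 | 1-{3β-[(tert-butyldimethylsilyl)oxy]-4-methylidene-2α-(pinacolatoboryl)-7β-[(R)-2,2,4-trimethyl-1,3-dioxolan-4-yl]-(3aα-H,7aβ-H)-octahydro-1H-inden-1β-yl}ethan-1-one | C=C1[C@H]2[C@@H](O[Si](C)(C)C(C)(C)C)[C@H](B3OC(C)(C)C(C)(C)O3)[C@@H](C(C)=O)[C@@H]2[C@@H]([C@]2(C)COC(C)(C)O2)CC1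
F7 | step 19 | 1β-[(S)-1-acetoxyethyl]-3β-[(tert-butyldimethylsilyl)oxy]-4-methylidene-5-oxo-7β-[(R)-2,2,4-trimethyl-1,3-dioxolan-4-yl]-(3aα-H,7aβ-H)-octahydro-1H-inden-2α-yl 2-methylpropanoate | C=C1[C@H]2[C@@H](O[Si](C)(C)C(C)(C)C)[C@H](OC(=O)C(C)C)[C@@H]([C@H](C)OC(C)=O)[C@@H]2[C@@H]([C@]2(C)COC(C)(C)O2)CC1=O
F8 | step 19 | 1β-[(S)-1-acetoxyethyl]-3β-[(tert-butyldimethylsilyl)oxy]-5β-hydroxy-4-methylidene-7β-[(R)-2,2,4-trimethyl-1,3-dioxolan-4-yl]-(3aα-H,7aβ-H)-octahydro-1H-inden-2α-yl 2-methylpropanoate | C=C1[C@H]2[C@@H](O[Si](C)(C)C(C)(C)C)[C@H](OC(=O)C(C)C)[C@@H]([C@H](C)OC(C)=O)[C@@H]2[C@@H]([C@]2(C)COC(C)(C)O2)C[C@H]1O
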